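**Retrosynthetic overview**
- The target is a cis-fused 2,6-diaryl-3,7-dioxabicyclo[3.3.0]octan-8-one with H-3, H-3a, H-6 and H-6a all on one face. The last two C–H bonds (C6, C6a) come from hydrogenation of a C6=C6a enol ether on its convex face, followed by desilylation.
- Key disconnection O5–C4H2: the dihydrofuran ring arises by iodide-catalysed Cloke–Wilson ring expansion of a 1-aroyl-3-oxabicyclo[3.1.0]hexan-2-one. The enabling feature is the cyclopropane CH2 (C6), bonded to C1, which carries both the lactone C=O and the aroyl C=O. Strain release therefore gives a doubly stabilised enolate whose ketone oxygen lies five atoms from that CH2.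
- The aroyl group is attached by Negishi acylation of the cyclopropane-lactone carboxylic acid with a catechol-derived arylzinc.
- The cyclopropane and γ-lactone form in one step from diallyl malonate and a (2R,3R)-epoxy tosylate (alkylation, 3-exo-tet epoxide opening with inversion, lactonisation). The trans-epoxide is translated into the aryl group cis to the cyclopropane CH2. The epoxide comes from syringaldehyde by silylation, Wittig olefination, reduction, Sharpless epoxidation and tosylation.
- Ring order: oxirane, then cyclopropane and γ-lactone together, then dihydrofuran (key step), then tetrahydrofuran by hydrogenation.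

Key step: step 10

Remark on the chemistry: the SMILES is read as the (3S,3aS,6S,6aR) isomer, with both aryl groups on the concave face of the bicycle. Furo[3,4-c]furan numbering is used for the bicyclic products.

**Step 1**
Reactants: 1 syringaldehyde (4-hydroxy-3,5-dimethoxybenzaldehyde)
Product: 2 3,5-dimethoxy-4-(triisopropylsilyloxy)benzaldehyde
Conditions: TIPSOTf, 2,6-lutidine, CH2Cl2, 0 °C to rt
Reagents that add atoms: triisopropylsilyl trifluoromethanesulfonate, CC(C)[Si](OS(=O)(=O)C(F)(F)F)(C(C)C)C(C)C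
Why: O-silylation of the hindered phenol with a silyl triflate and a non-nucleophilic base should install a group that resists the alkoxide, organometallic and hydrogenation steps and leaves with fluoride.

**Step 2**
Reactants: 2 3,5-dimethoxy-4-(triisopropylsilyloxy)benzaldehyde; 3 ethyl (triphenylphosphoranylidene)acetate
Product: 4 ethyl (E)-3-[3,5-dimethoxy-4-(triisopropylsilyloxy)phenyl]prop-2-enoate
Conditions: toluene, 80 °C
Reagents that add atoms: none
Why: Wittig olefination with a stabilised ylide should give the (E)-cinnamate, the geometry that later becomes the trans-epoxide.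

**Step 3**
Reactants: 4 ethyl (E)-3-[3,5-dimethoxy-4-(triisopropylsilyloxy)phenyl]prop-2-enoate
Product: 5 (E)-3-[3,5-dimethoxy-4-(triisopropylsilyloxy)phenyl]prop-2-en-1-ol
Conditions: i-Bu2AlH, CH2Cl2, -78 to 0 °C; aq. KNaC4H4O6 work-up
Reagents that add atoms: none
Why: 1,2-reduction of the conjugated ester with i-Bu2AlH should give the allylic alcohol without touching the alkene or the aryl silyl ether.

**Step 4**
Reactants: 5 (E)-3-[3,5-dimethoxy-4-(triisopropylsilyloxy)phenyl]prop-2-en-1-ol
Product: 6 [(2R,3R)-3-[3,5-dimethoxy-4-(triisopropylsilyloxy)phenyl]oxiran-2-yl]methanol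
Conditions: Ti(OiPr)4 (10 mol%), D-(-)-diisopropyl tartrate (12 mol%), t-BuOOH, 4 Å molecular sieves, CH2Cl2, -20 °C; basic work-up
Reagents that add atoms: tert-butyl hydroperoxide, CC(C)(C)OO
Why: Sharpless asymmetric epoxidation of the (E)-allylic alcohol with the D-(-)-tartrate ligand should deliver oxygen to the face that gives the (2R,3R) trans-epoxide, which sets both C3 and C3a of the target.

**Step 5**
Reactants: 6 [(2R,3R)-3-[3,5-dimethoxy-4-(triisopropylsilyloxy)phenyl]oxiran-2-yl]methanol
Product: 7 [(2R,3R)-3-[3,5-dimethoxy-4-(triisopropylsilyloxy)phenyl]oxiran-2-yl]methyl 4-methylbenzenesulfonate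
Conditions: TsCl, Et3N, DMAP (cat.), CH2Cl2, 0 °C
Reagents that add atoms: 4-methylbenzenesulfonyl chloride, Cc1ccc(cc1)S(=O)(=O)Cl
Why: Sulfonylation of the primary alcohol under basic conditions should activate C1 for SN2 displacement without opening the acid-sensitive aryl epoxide.

**Step 6**
Reactants: 7 [(2R,3R)-3-[3,5-dimethoxy-4-(triisopropylsilyloxy)phenyl]oxiran-2-yl]methyl 4-methylbenzenesulfonate; 8 diallyl malonate
Product: 11 allyl (1S,4S,5R)-4-[3,5-dimethoxy-4-(triisopropylsilyloxy)phenyl]-2-oxo-3-oxabicyclo[3.1.0]hexane-1-carboxylate, via epoxy malonate 9 (not isolated), via cyclopropyl alkoxide 10 (not isolated)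
Conditions: NaH, THF, 0 °C, then 7, rt to 60 °C; aq. NH4Cl
Reagents that add atoms: none
Why: C-alkylation of sodium diallyl malonate at the primary tosylate (SN2) gives 9, whose malonate anion opens the oxirane at C2 in the 3-exo-tet mode with inversion (the epichlorohydrin–malonate cyclopropanation type) to give 10, and the benzylic alkoxide then lactonises onto the cis ester; C4 keeps the configuration of epoxide C3, C5 is the inverted C2 and C1 is fixed by the cis ring fusion, so the trans-epoxide is translated stereospecifically into the aryl group cis to the cyclopropane CH2.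

**Step 7**
Reactants: 11 allyl (1S,4S,5R)-4-[3,5-dimethoxy-4-(triisopropylsilyloxy)phenyl]-2-oxo-3-oxabicyclo[3.1.0]hexane-1-carboxylate
Product: 12 (1S,4S,5R)-4-[3,5-dimethoxy-4-(triisopropylsilyloxy)phenyl]-2-oxo-3-oxabicyclo[3.1.0]hexane-1-carboxylic acid
Conditions: Pd(PPh3)4 (3 mol%), N-methylaniline, THF, rt; dilute citric acid wash
Reagents that add atoms: none
Why: Tsuji–Trost-type deallylation with a weakly basic amine as allyl acceptor should free the acid under neutral conditions that spare the lactone, the electrophilic cyclopropane and the silyl ether.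

**Step 8**
Reactants: 13 4-bromocatechol (4-bromobenzene-1,2-diol)
Product: 14 4-bromo-1,2-bis(tert-butyldimethylsilyloxy)benzene
Conditions: TBSCl, imidazole, DMF, rt
Reagents that add atoms: tert-butyldimethylsilyl chloride, CC(C)(C)[Si](C)(C)Cl
Why: Standard bis-silylation of the catechol should give a partner that tolerates halogen–metal exchange and is later unmasked with fluoride together with the other silyl ether.

**Step 9**
Reactants: 12 (1S,4S,5R)-4-[3,5-dimethoxy-4-(triisopropylsilyloxy)phenyl]-2-oxo-3-oxabicyclo[3.1.0]hexane-1-carboxylic acid; 14 4-bromo-1,2-bis(tert-butyldimethylsilyloxy)benzene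
Product: 18 (1S,4S,5R)-1-[3,4-bis(tert-butyldimethylsilyloxy)benzoyl]-4-[3,5-dimethoxy-4-(triisopropylsilyloxy)phenyl]-3-oxabicyclo[3.1.0]hexan-2-one, via acid chloride 15 (not isolated), via aryllithium 16 (not isolated), via arylzinc chloride 17 (not isolated)
Conditions: (a) 12, 1-chloro-N,N,2-trimethylprop-1-en-1-amine, CH2Cl2, 0 °C to rt; (b) 14, n-BuLi, THF, -78 °C, then ZnCl2, -78 to 0 °C; (c) solutions from (a) and (b), Pd(PPh3)4 (5 mol%), THF, 0 °C to rt
Reagents that add atoms: none
Why: Negishi acylation of the acid chloride, made under neutral conditions, with the arylzinc reagent should give the aryl ketone chemoselectively, since organozinc reagents do not add to the lactone or the product ketone and the quaternary C1 cannot form a ketene or epimerise.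

**Step 10**
Reactants: 18 (1S,4S,5R)-1-[3,4-bis(tert-butyldimethylsilyloxy)benzoyl]-4-[3,5-dimethoxy-4-(triisopropylsilyloxy)phenyl]-3-oxabicyclo[3.1.0]hexan-2-one
Product: 20 (3S,3aS)-6-[3,4-bis(tert-butyldimethylsilyloxy)phenyl]-3-[3,5-dimethoxy-4-(triisopropylsilyloxy)phenyl]-3a,4-dihydro-1H,3H-furo[3,4-c]furan-1-one, via iodomethyl enolate 19 (not isolated)
Conditions: n-Bu4NI (20 mol%), DMF, 80 °C, argon, dark
Reagents that add atoms: none
Why: Iodide attacks the unsubstituted cyclopropane carbon C6 of 18 in an SN2 sense and the strained C1–C6 bond leaves as the tetrabutylammonium enolate 19, whose charge is shared by the lactone and aryl ketone carbonyl groups on C1; the ketone-derived enolate oxygen then displaces iodide from the same CH2, forming the O–CH2 bond and freeing the catalyst. The closest known reaction type is the halide- or amine-catalysed Cloke–Wilson rearrangement of 1-acylcyclopropane-1-carboxylates to 4,5-dihydrofuran-3-carboxylates, here applied to a lactone-fused member of that class. The dihydrofuran ring closes in the 5-exo-tet mode by O-alkylation of the enolate. No stereocentre is formed; C4 and C5 of 18 are untouched because the bond that breaks is C1–C6 and the attack is at the CH2, so they appear unchanged as C3 and C3a of 20. The step needs attack at C6 rather than at C5 or the benzylic lactone carbon, which the lower substitution of C6 and its alignment with both carbonyl groups should secure; it also needs O- over C-alkylation, which is secured because C-alkylation only returns 18 and closure through the lactone carbonyl oxygen would give a bridgehead ketene acetal, so the equilibrium should drain into 20 with loss of the ring strain.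

**Step 11**
Reactants: 20 (3S,3aS)-6-[3,4-bis(tert-butyldimethylsilyloxy)phenyl]-3-[3,5-dimethoxy-4-(triisopropylsilyloxy)phenyl]-3a,4-dihydro-1H,3H-furo[3,4-c]furan-1-one
Product: 21 (3S,3aS,6S,6aR)-6-[3,4-bis(tert-butyldimethylsilyloxy)phenyl]-3-[3,5-dimethoxy-4-(triisopropylsilyloxy)phenyl]tetrahydro-1H,3H-furo[3,4-c]furan-1-one
Conditions: H2 (10 atm), Rh/Al2O3 (5 wt%), EtOAc, rt
Reagents that add atoms: none
Why: Heterogeneous syn-hydrogenation of the tetrasubstituted β-alkoxy acrylate from the convex face (the face of H-3a, opposite the C3 aryl group) should set C6 (S) and C6a (R) together, giving the cis ring fusion and the C6 aryl group on the concave face; Rh/Al2O3 is chosen for its low activity in benzylic C–O hydrogenolysis.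

**Step 12**
Reactants: 21 (3S,3aS,6S,6aR)-6-[3,4-bis(tert-butyldimethylsilyloxy)phenyl]-3-[3,5-dimethoxy-4-(triisopropylsilyloxy)phenyl]tetrahydro-1H,3H-furo[3,4-c]furan-1-one
Product: 22 (3S,3aS,6S,6aR)-6-(3,4-dihydroxyphenyl)-3-(4-hydroxy-3,5-dimethoxyphenyl)tetrahydro-1H,3H-furo[3,4-c]furan-1-one
Conditions: n-Bu4NF, AcOH, THF, 0 °C, argon
Reagents that add atoms: none
Why: Fluoride desilylation of the three aryl silyl ethers, buffered with acetic acid, should keep the phenols protonated so that neither quinone-methide ionisation at C3 nor base-induced opening of the β-alkoxy lactone can scramble the stereocentres.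

**Compound list**
1 | syringaldehyde (4-hydroxy-3,5-dimethoxybenzaldehyde) | O=Cc1cc(OC)c(O)c(OC)c1 | starting material
2 | 3,5-dimethoxy-4-(triisopropylsilyloxy)benzaldehyde | O=Cc1cc(OC)c(O[Si](C(C)C)(C(C)C)C(C)C)c(OC)c1 | intermediate
3 | ethyl (triphenylphosphoranylidene)acetate | CCOC(=O)C=P(c1ccccc1)(c1ccccc1)c1ccccc1 | starting material
4 | ethyl (E)-3-[3,5-dimethoxy-4-(triisopropylsilyloxy)phenyl]prop-2-enoate | CCOC(=O)/C=C/c1cc(OC)c(O[Si](C(C)C)(C(C)C)C(C)C)c(OC)c1 | intermediate
5 | (E)-3-[3,5-dimethoxy-4-(triisopropylsilyloxy)phenyl]prop-2-en-1-ol | OC/C=C/c1cc(OC)c(O[Si](C(C)C)(C(C)C)C(C)C)c(OC)c1 | intermediate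
6 | [(2R,3R)-3-[3,5-dimethoxy-4-(triisopropylsilyloxy)phenyl]oxiran-2-yl]methanol | OC[C@H]1O[C@@H]1c2cc(OC)c(O[Si](C(C)C)(C(C)C)C(C)C)c(OC)c2 | intermediate
7 | [(2R,3R)-3-[3,5-dimethoxy-4-(triisopropylsilyloxy)phenyl]oxiran-2-yl]methyl 4-methylbenzenesulfonate | Cc1ccc(cc1)S(=O)(=O)OC[C@H]2O[C@@H]2c3cc(OC)c(O[Si](C(C)C)(C(C)C)C(C)C)c(OC)c3 | intermediate
8 | diallyl malonate | C=CCOC(=O)CC(=O)OCC=C | starting material
9 | diallyl 2-{[(2R,3R)-3-[3,5-dimethoxy-4-(triisopropylsilyloxy)phenyl]oxiran-2-yl]methyl}propanedioate | C=CCOC(=O)C(C[C@H]1O[C@@H]1c2cc(OC)c(O[Si](C(C)C)(C(C)C)C(C)C)c(OC)c2)C(=O)OCC=C | intermediate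
10 | sodium alkoxide of diallyl (2R)-2-{(S)-[3,5-dimethoxy-4-(triisopropylsilyloxy)phenyl](hydroxy)methyl}cyclopropane-1,1-dicarboxylate | C=CCOC(=O)C1(C(=O)OCC=C)C[C@H]1[C@H]([O-])c2cc(OC)c(O[Si](C(C)C)(C(C)C)C(C)C)c(OC)c2.[Na+] | intermediate
11 | allyl (1S,4S,5R)-4-[3,5-dimethoxy-4-(triisopropylsilyloxy)phenyl]-2-oxo-3-oxabicyclo[3.1.0]hexane-1-carboxylate | C=CCOC(=O)[C@]12C[C@H]1[C@@H](c3cc(OC)c(O[Si](C(C)C)(C(C)C)C(C)C)c(OC)c3)OC2=O | intermediate
12 | (1S,4S,5R)-4-[3,5-dimethoxy-4-(triisopropylsilyloxy)phenyl]-2-oxo-3-oxabicyclo[3.1.0]hexane-1-carboxylic acid | OC(=O)[C@]12C[C@H]1[C@@H](c3cc(OC)c(O[Si](C(C)C)(C(C)C)C(C)C)c(OC)c3)OC2=O | intermediate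
13 | 4-bromocatechol (4-bromobenzene-1,2-diol) | Oc1ccc(Br)cc1O | starting material
14 | 4-bromo-1,2-bis(tert-butyldimethylsilyloxy)benzene | CC(C)(C)[Si](C)(C)Oc1ccc(Br)cc1O[Si](C)(C)C(C)(C)C | intermediate
15 | (1R,4S,5R)-4-[3,5-dimethoxy-4-(triisopropylsilyloxy)phenyl]-2-oxo-3-oxabicyclo[3.1.0]hexane-1-carbonyl chloride | ClC(=O)[C@]12C[C@H]1[C@@H](c3cc(OC)c(O[Si](C(C)C)(C(C)C)C(C)C)c(OC)c3)OC2=O | intermediate
16 | [3,4-bis(tert-butyldimethylsilyloxy)phenyl]lithium | [Li]c1ccc(O[Si](C)(C)C(C)(C)C)c(O[Si](C)(C)C(C)(C)C)c1 | intermediate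
17 | [3,4-bis(tert-butyldimethylsilyloxy)phenyl]zinc chloride | Cl[Zn]c1ccc(O[Si](C)(C)C(C)(C)C)c(O[Si](C)(C)C(C)(C)C)c1 | intermediate
18 | (1S,4S,5R)-1-[3,4-bis(tert-butyldimethylsilyloxy)benzoyl]-4-[3,5-dimethoxy-4-(triisopropylsilyloxy)phenyl]-3-oxabicyclo[3.1.0]hexan-2-one | O=C(c1ccc(O[Si](C)(C)C(C)(C)C)c(O[Si](C)(C)C(C)(C)C)c1)[C@]23C[C@H]2[C@@H](c4cc(OC)c(O[Si](C(C)C)(C(C)C)C(C)C)c(OC)c4)OC3=O | intermediate
19 | tetrabutylammonium enolate of (4R,5S)-3-[3,4-bis(tert-butyldimethylsilyloxy)benzoyl]-5-[3,5-dimethoxy-4-(triisopropylsilyloxy)phenyl]-4-(iodomethyl)oxolan-2-one | CCCC[N+](CCCC)(CCCC)CCCC.[O-]C(c1ccc(O[Si](C)(C)C(C)(C)C)c(O[Si](C)(C)C(C)(C)C)c1)=C2C(=O)O[C@H](c3cc(OC)c(O[Si](C(C)C)(C(C)C)C(C)C)c(OC)c3)[C@@H]2CI | intermediate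
20 | (3S,3aS)-6-[3,4-bis(tert-butyldimethylsilyloxy)phenyl]-3-[3,5-dimethoxy-4-(triisopropylsilyloxy)phenyl]-3a,4-dihydro-1H,3H-furo[3,4-c]furan-1-one | O=C1O[C@H](c3cc(OC)c(O[Si](C(C)C)(C(C)C)C(C)C)c(OC)c3)[C@@H]2COC(c3ccc(O[Si](C)(C)C(C)(C)C)c(O[Si](C)(C)C(C)(C)C)c3)=C12 | intermediate
21 | (3S,3aS,6S,6aR)-6-[3,4-bis(tert-butyldimethylsilyloxy)phenyl]-3-[3,5-dimethoxy-4-(triisopropylsilyloxy)phenyl]tetrahydro-1H,3H-furo[3,4-c]furan-1-one | COc1cc([C@H]2OC(=O)[C@@H]3[C@H]2CO[C@@H]3c2ccc(O[Si](C)(C)C(C)(C)C)c(O[Si](C)(C)C(C)(C)C)c2)cc(OC)c1O[Si](C(C)C)(C(C)C)C(C)C | intermediate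
22 | (3S,3aS,6S,6aR)-6-(3,4-dihydroxyphenyl)-3-(4-hydroxy-3,5-dimethoxyphenyl)tetrahydro-1H,3H-furo[3,4-c]furan-1-one | COc1cc([C@H]2OC(=O)[C@@H]3[C@H]2CO[C@@H]3c2ccc(O)c(O)c2)cc(OC)c1O | target

**Step count and risks**
Total step count: 12. Longest linear sequence: 11 (steps 1 to 7 and 9 to 12).

Steps most likely to fail:

Step 10. The iodide opening of the cyclopropane may be too slow at a temperature the silyl ethers tolerate. The ring-opened enolate may also simply return to the cyclopropane by C-alkylation, or iodide may attack the benzylic lactone carbon and erode C3. The fallback sets out from 18 and replaces nucleophilic catalysis by a stoichiometric two-stage sequence. MgI2 in toluene at rt should open the chelated keto lactone at the CH2 and, after a buffered quench, give (4R,5S)-3-[3,4-bis(tert-butyldimethylsilyloxy)benzoyl]-5-[3,5-dimethoxy-4-(triisopropylsilyloxy)phenyl]-4-(iodomethyl)oxolan-2-one F1 as a keto/enol mixture. Ag2CO3 in toluene should then pull off the iodide while the enol oxygen closes the ring (silver-assisted O-alkylation of a β-dicarbonyl compound). The sequence comes back to the route at 20.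

Step 11. Hydrogen uptake at the tetrasubstituted, donor–acceptor alkene may be sluggish. Forcing it may cause hydrogenolysis of the benzylic lactone or ether C–O bonds, or saturation of an arene. The fallback sets out from 20 and uses ionic hydrogenation with Et3SiH and CF3CO2H in CH2Cl2 at -40 °C. C-protonation at C6a should give the cis-fused (3S,3aS,6aR)-6-aryl oxocarbenium trifluoroacetate F2, which should accept hydride from the convex face. The sequence comes back to the route at 21 with the same configuration at C6 and C6a.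

Step 6. The malonate anion may open the oxirane at the benzylic carbon instead of displacing the tosylate. The alkoxide released on lactonisation may also attack the silyl ether or the product cyclopropane. The fallback sets out from 5 and makes the C–C bond before the epoxide. CBr4 and PPh3 in CH2Cl2 at 0 °C should give (E)-3-[3,5-dimethoxy-4-(triisopropylsilyloxy)phenyl]prop-2-enyl bromide F3. Alkylation of the sodium salt of excess 8 with F3 in THF should give diallyl (E)-2-{3-[3,5-dimethoxy-4-(triisopropylsilyloxy)phenyl]prop-2-enyl}propanedioate F4. Shi epoxidation of the trans-styrene unit of F4 (D-fructose-derived ketone catalyst, KHSO5, K2CO3 buffer, MeCN/H2O, 0 °C) should give the (2R,3R)-epoxide 9. NaH in THF at 60 °C should then close 9 through 10. The sequence comes back to the route at 11.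

**Further compounds**
F1 | step 10 | (4R,5S)-3-[3,4-bis(tert-butyldimethylsilyloxy)benzoyl]-5-[3,5-dimethoxy-4-(triisopropylsilyloxy)phenyl]-4-(iodomethyl)oxolan-2-one (C3 epimers and enol form) | O=C(c1ccc(O[Si](C)(C)C(C)(C)C)c(O[Si](C)(C)C(C)(C)C)c1)C2C(=O)O[C@H](c3cc(OC)c(O[Si](C(C)C)(C(C)C)C(C)C)c(OC)c3)[C@@H]2CI
F2 | step 11 | (3S,3aS,6aR)-6-[3,4-bis(tert-butyldimethylsilyloxy)phenyl]-3-[3,5-dimethoxy-4-(triisopropylsilyloxy)phenyl]-1-oxo-3,3a,4,6a-tetrahydro-1H-furo[3,4-c]furan-5-ium trifluoroacetate | O=C1O[C@H](c3cc(OC)c(O[Si](C(C)C)(C(C)C)C(C)C)c(OC)c3)[C@@H]2C[O+]=C(c3ccc(O[Si](C)(C)C(C)(C)C)c(O[Si](C)(C)C(C)(C)C)c3)[C@H]12.[O-]C(=O)C(F)(F)F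
F3 | step 6 | (E)-3-[3,5-dimethoxy-4-(triisopropylsilyloxy)phenyl]prop-2-enyl bromide | BrC/C=C/c1cc(OC)c(O[Si](C(C)C)(C(C)C)C(C)C)c(OC)c1
F4 | step 6 | diallyl (E)-2-{3-[3,5-dimethoxy-4-(triisopropylsilyloxy)phenyl]prop-2-enyl}propanedioate | C=CCOC(=O)C(C/C=C/c1cc(OC)c(O[Si](C(C)C)(C(C)C)C(C)C)c(OC)c1)C(=O)OCC=C
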